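The ratio to read from these runs is the odds on the coupling partner: target made against the rest of the coupling partner charged, which I assume ended elsewhere, with odds of one, the even split, as the zero of the scale.

| setting | elm | oak | south-east | south | north-east | north |
|---|---|---|---|---|---|---|
| starting material | 0.013 M | 0.030 M | 0.020 M | 0.020 M | 0.020 M | 0.020 M |
| coupling partner | 0.036 M | 0.036 M | 0.0360 M | 0.0360 M | 0.0360 M | 0.0360 M |
| second substrate | 0.020 M | 0.020 M | 0.0200 M | 0.0200 M | 0.0200 M | 0.0200 M |
| temperature | 66 °C | 91 °C | 85 °C | 70 °C | 55 °C | 100 °C |
| remark | run made earlier | run made earlier |  |  |  |  |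
| time |  |  | 5.0 min | 5.0 min | 5.0 min | 5.0 min |

- elm (time / min: target / %): 0.833: 33.4; 2.50: 35.3; 4.00: 36.1; 6.00: 35.5; 10.0: 35.3; 12.0: 36.7; 15.0: 34.8
- oak (time / min: target / %): 0.833: 20.5; 1.50: 21.3; 2.50: 20.0; 3.00: 20.2; 4.00: 20.0; 5.00: 20.7; 6.00: 20.8

(each reading ± 0.5 percentage points)

- the best flask by amount of target, in percent of the starting material charged; "all alike" if 1.5 percentage points covers them all (south-east / south / north-east / north / all alike)
- amount of target at the end, in percent of the starting material charged, south-east
- amount of target at the end, in percent of the starting material charged, south
- amount of target at the end, in percent of the starting material charged, north-east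
- amount of target at the end, in percent of the starting material charged, north



You see both runs lie flat after their first reading, so I take the later readings as end values, which makes 0.00463 M of target in elm and 0.00615 M in oak, and the odds 0.148 and 0.206, both far below the even split . Oak was hotter but also held more starting material, so I assume that the odds grow in proportion to the starting material, and I define the capture strength κ, the odds divided by the starting material charged, which is 11.4 M⁻¹ in elm and lower in oak, at 6.87 M⁻¹. That loss by a factor 1.65 between 66 °C and 91 °C, spread evenly over the degrees, gives κ = 14.2 M⁻¹ in north-east and 5.73 M⁻¹ in north. Turning κ back into odds and the odds into target, my reckoning gives 39.7% for north-east, 31.2% for south, 24.2% for south-east and 18.5% for north, so north-east stands highest.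

The weak link is that κ uses the starting material as charged, though it falls as target forms. If you reforge it with the charge minus half the target made, κ for north-east becomes 17.9 M⁻¹ and the flask gives 40.2%, so I keep the reckoning.

The forecast, reasoning that “Competing pathways usually respond to both”, also named north-east but gave it 31.5%, with 28.5% for south, 25.5% for south-east and 22.5% for north.

The flasks give 42.0% in north-east, 31.8% in south, 23.5% in south-east and 17.2% in north, so the best is north-east.

    starting material + coupling partner → target (k = 1.53 M⁻¹ s⁻¹, Ea = 46.0 kJ mol⁻¹)
    second substrate + coupling partner → second product (k = 9.63 M⁻¹ s⁻¹, Ea = 52.0 kJ mol⁻¹)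
    starting material + second substrate → cross product (k = 3.18 M⁻¹ s⁻¹, Ea = 58.0 kJ mol⁻¹)
    2 coupling partner → self-condensation product (k = 0.158 M⁻¹ s⁻¹, Ea = 75.0 kJ mol⁻¹)
    coupling partner → decomposed reagent (k = 0.0419 s⁻¹, Ea = 83.0 kJ mol⁻¹)
    (constants at 70 °C)

Read back from north, κ is 5.30 M⁻¹ against my 5.73 M⁻¹. The main reason north holds so little target is the decomposition of the coupling partner to decomposed reagent: with that step taken away, north gives 68.6% instead of 17.2%. The coupling partner is the limiting reagent there, standing at 0% of its charge after 5.00 min while 49.5% of the starting material remains.

For the neighbour like north at 115 °C, κ carried on from elm is 4.24 M⁻¹, which gives 14.1% of target; the flask gives 12.7%.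

The data were generated by integration with made-up constants.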